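## Retrosynthetic overview

1. Target 9 ⇐ one global LiAlH4 reduction of the all-trans 1-aryl-tetralin-2,3-diester 8 (esters → CH2OH, aryl acetates → phenols).
2. C1–H of 8 ⇐ retentive hydrogenolysis (Raney Ni) of the tertiary, bis-benzylic C1–OH in tetralol 7.
3. Ring B of 7 (bonds C1–C2 and C3–C4, plus all three stereocentres) ⇐ photoenolisation/Diels–Alder: ring A of 2-methylbenzophenone 3 is photo-dearomatised to a hydroxy-o-quinodimethane and trapped by the chiral fumarate 6.
4. Benzophenone 3 ⇐ Friedel–Crafts aroylation of creosol acetate 2 with O-acetylsyringic acid 1; fumarate 6 ⇐ fumaryl chloride 4 + methyl (R)-lactate 5.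
5. Rings A and C are bought; ring B is the only ring formed, in step 3.

Tetralin numbering: C1 = CH(aryl), C2 and C3 = carbons bearing CH2OH, C4 = CH2, C6 = OMe, C7 = OH. The target is (1R,2S,3S), all-trans.

Assumption 1: 2-methoxy-4-methylphenyl acetate (the acetate of the wood-tar/lignin phenol creosol) and 4-acetoxy-3,5-dimethoxybenzoic acid are purchased; if not, each is one Ac2O/pyridine step from creosol or syringic acid.

Assumption 2: the sense of facial induction is assigned from recalled precedent, not derived: (S)-lactate and (S)-mandelate fumarates are taken to give the (+)-isolariciresinol (2R,3R-diol) series with hydroxy-o-quinodimethanes. The target is the (2S,3S) series, so the (R)-lactate is used; this must be confirmed by [α]D/CD on 9.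

## Route

**Step 1**
Reactants: 1, 4-acetoxy-3,5-dimethoxybenzoic acid; 2, 2-methoxy-4-methylphenyl acetate
Product: 3, 5-(4-acetoxy-3,5-dimethoxybenzoyl)-2-methoxy-4-methylphenyl acetate
Conditions: TFAA (4 equiv), 85% H3PO4 (1 equiv), CH2Cl2, 0 → 40 °C
Reagents that add atoms: none
Why: Friedel–Crafts acylation through the in-situ mixed anhydride; attack occurs at the one ring position that is para to OMe and ortho to CH3, and the acetates survive these Lewis-acid-free conditions and prevent O-acylation (no stereocentre).

**Step 2**
Reactants: 4, fumaryl chloride; 5, methyl (R)-lactate (2 equiv)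
Product: 6, bis[(2R)-1-methoxy-1-oxopropan-2-yl] (2E)-but-2-enedioate
Conditions: pyridine (2.2 equiv), CH2Cl2, 0 °C → rt
Reagents that add atoms: none
Why: Simple O-acylation of the secondary alcohol by the acid chloride; the lactate stereocentre is not involved and the E-alkene is retained.

**Step 3 (key step)**
Reactants: 3, the 2-methylbenzophenone; 6, the chiral fumarate (2 equiv)
Product: 7, bis[(2R)-1-methoxy-1-oxopropan-2-yl] (1S,2R,3S)-7-acetoxy-1-(4-acetoxy-3,5-dimethoxyphenyl)-1-hydroxy-6-methoxy-1,2,3,4-tetrahydronaphthalene-2,3-dicarboxylate (1-OH cis to the C2 ester, 1-aryl trans to it, 2,3-trans)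
Conditions: hν 365 nm (LED, Pyrex or FEP flow coil), degassed PhMe (0.03 M), 20 °C
Reagents that add atoms: none
Why: Photoenolisation/Diels–Alder: 1,5-H abstraction by the n,π* ketone dearomatises ring A to the long-lived (E)-hydroxy-o-quinodimethane (OH outward, aryl inward), which adds to the fumarate and re-aromatises. The ester next to the C(OH)Ar terminus sits endo, H-bonded to the dienol OH (exo would clash with both terminus substituents), which sets 1-OH cis and 1-Ar trans to the C2 ester; the E-fumarate gives 2,3-trans; the lactate auxiliaries select the fumarate face (Assumption 2).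

**Step 4**
Reactants: 7
Product: 8, bis[(2R)-1-methoxy-1-oxopropan-2-yl] (1R,2S,3S)-7-acetoxy-1-(4-acetoxy-3,5-dimethoxyphenyl)-6-methoxy-1,2,3,4-tetrahydronaphthalene-2,3-dicarboxylate (all-trans)
Conditions: Raney Ni (W-2, washed neutral, large excess), H2 (1 atm), EtOAc–EtOH, 50 °C
Reagents that add atoms: none (H only)
Why: Heterogeneous hydrogenolysis of a benzylic alcohol on Raney nickel goes with retention (the OH binds the Ni surface and H is delivered to the same face; Pd gives inversion), so H takes the place of OH and the aryl stays trans to the C2 ester. The 1S → 1R change is only a CIP priority change; the aryl acetates stop quinone-methide ionisation at C1.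

**Step 5**
Reactants: 8
Product: 9, (1R,2S,3S)-1-(4-hydroxy-3,5-dimethoxyphenyl)-2,3-bis(hydroxymethyl)-6-methoxy-1,2,3,4-tetrahydronaphthalen-7-ol (target, CID 70697973)
Conditions: LiAlH4 (8 equiv), THF, 0 °C → rt; Rochelle salt, then pH 5, EtOAc extraction
Reagents that add atoms: none (H only)
Why: Global hydride reduction of both lactyl esters to CH2OH and cleavage of both aryl acetates; propane-1,2-diol, EtOH and MeOH are water-soluble by-products, and reduction outpaces enolisation so no stereocentre is touched.

## Compound list

1 | 4-acetoxy-3,5-dimethoxybenzoic acid | COc1cc(C(=O)O)cc(OC)c1OC(C)=O | starting material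
2 | 2-methoxy-4-methylphenyl acetate (creosol acetate) | Cc1ccc(OC(C)=O)c(OC)c1 | starting material
3 | 5-(4-acetoxy-3,5-dimethoxybenzoyl)-2-methoxy-4-methylphenyl acetate | Cc1cc(OC)c(OC(C)=O)cc1C(=O)c1cc(OC)c(OC(C)=O)c(OC)c1 | intermediate
4 | fumaryl chloride | O=C(Cl)/C=C/C(=O)Cl | starting material
5 | methyl (R)-lactate | C[C@@H](O)C(=O)OC | starting material
6 | bis[(2R)-1-methoxy-1-oxopropan-2-yl] fumarate | COC(=O)[C@@H](C)OC(=O)/C=C/C(=O)O[C@H](C)C(=O)OC | intermediate
7 | (1S,2R,3S)-1-hydroxy-1-aryl tetralin bis-lactyl diester (cycloadduct) | COc1cc2c(cc1OC(C)=O)[C@@](O)(c1cc(OC)c(OC(C)=O)c(OC)c1)[C@H](C(=O)O[C@H](C)C(=O)OC)[C@@H](C(=O)O[C@H](C)C(=O)OC)C2 | intermediate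
8 | (1R,2S,3S)-1-aryl tetralin bis-lactyl diester (all-trans) | COc1cc2c(cc1OC(C)=O)[C@@H](c1cc(OC)c(OC(C)=O)c(OC)c1)[C@H](C(=O)O[C@H](C)C(=O)OC)[C@@H](C(=O)O[C@H](C)C(=O)OC)C2 | intermediate
9 | (1R,2S,3S)-1-(4-hydroxy-3,5-dimethoxyphenyl)-2,3-bis(hydroxymethyl)-6-methoxy-1,2,3,4-tetrahydronaphthalen-7-ol | COc1cc2c(cc1O)[C@@H](c1cc(OC)c(O)c(OC)c1)[C@H](CO)[C@@H](CO)C2 | target

## Summary

Total steps: 5. Longest linear sequence: 4 (1/2 → 3 → 7 → 8 → 9).

Steps most likely to fail:

1. **Step 3 (photoenolisation/Diels–Alder).** Risks: the fumarate may quench the ketone triplet (with E→Z isomerisation), the dienol may revert to ketone, and the facial selectivity may be low or of the opposite sense. Fallback: decouple photochemistry from cycloaddition. Irradiate 3 in SO2-saturated benzene to trap the dienol as the 1-aryl-1-hydroxy-1,3-dihydrobenzo[c]thiophene 2,2-dioxide, then extrude SO2 thermally (80–110 °C, ZnO) in the presence of 6. If the sense of induction is reversed, use the fumarate of methyl (S)-lactate.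

2. **Step 4 (retentive C1–OH hydrogenolysis).** Risks: partial inversion, or dehydration followed by hydrogenation, giving the 1,2-cis epimer. Fallback: relay the stereochemistry through the alkene. Dehydrate 7 (TsOH, PhMe) to the 1-aryl-3,4-dihydronaphthalene-2,3-diester; hydrogenate over Pd/C (H2 adds anti to the C3 ester, giving the correct C1 with C2 cis); epimerise C2 with NaOMe/MeOH to the all-trans dimethyl ester; then LiAlH4.

3. **Step 1 (direct aroylation).** Risks: sluggish acylation of the acetoxy-deactivated arene, or acetyl scrambling. Fallback: build the ketone by organometallic addition. Brominate O-benzylcreosol para to OMe, do Br/Li exchange, add to 4-benzyloxy-3,5-dimethoxybenzaldehyde and oxidise with MnO2 to the dibenzyl benzophenone. The benzyl ethers are then removed by H2/Pd–C after the LiAlH4 step.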